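Write the balance of the partner, the limiting reagent here, whose 1.80 M stands below the 2.0 M of substrate.

| flask | substrate | partner | free catalyst | temperature | time | remark |
|---|---|---|---|---|---|---|
| noon | 2.0 M | 1.80 M | 4.0 mM | 55 °C | 6.0 min |  |
| summer | 2.0 M | 1.80 M | 4.0 mM |  | 6.0 min | at 55 °C until 2.0 min, from then on at 35 °C |
| winter | 2.0 M | 1.80 M | 4.0 mM | 35 °C | 6.0 min |  |

- the list of constants is for 35 °C, to be carried to other temperatures by the activation energies and enthalpies

1. the flask with the highest amount of product, in percent of the substrate charged ("all alike" if they lie within 1.5 percentage points) (noon / summer / winter / all alike)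
2. final product, as a percentage of the substrate charged, in noon
3. final product, as a percentage of the substrate charged, in summer
4. final product, as a percentage of the substrate charged, in winter

    partner + free catalyst ⇌ catalyst intermediate A (K1 = 6.0 /M, k1 = 46 /M/s, Ea1 = 39.0 kJ/mol, ΔH1 = 34.0 kJ/mol)
    substrate + catalyst intermediate A ⇌ catalyst intermediate B (K2 = 0.58 /M, k2 = 1.3 /M/s, Ea2 = 56.0 kJ/mol, ΔH2 = −90.0 kJ/mol)
    catalyst intermediate B → free catalyst + product (k3 = 12 /s, Ea3 = 79.0 kJ/mol)
    partner → decomposed reagent (k4 = 0.0011 /s, Ea4 = 97.0 kJ/mol)
    (constants at 35 °C)

I reckon with the catalyst sitting as catalyst intermediate A, since the partner charge times its binding constant is 10.8 at 35 °C. Substrate that binds there falls back or goes on to product. The ratio b of back to on is 0.187 in winter and 0.919 in noon; to carry a constant to 55 °C, I raise the decomposition's factor of 10 to that constant's energy over the decomposition's activation energy. So substrate decays pseudo-first-order with λ, the binding rate constant times the catalyst charge over the sum of one and b: 0.263 /min in winter, 0.616 /min in noon.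

The partner loses the same amount and also decomposes with constant k_d, 0.066 /min in winter and 0.663 /min in noon. Their ratio ρ = λ/k_d is 3.98 in winter and 0.929 in noon. This ρ, the selectivity factor of catalyst against decomposition for the partner, closes the balance. With u = 1 − 1/ρ and β the partner charge over the substrate charge, the partner reaches zero at conversion X = 1 − (1 − βu)^(1/u).

That gives 58.1% in noon, at 1.41 min. Summer matches it, since this comes before the cooling. For winter I reckon 77.6%, at 5.69 min, barely inside the run. Loading weakens as the partner thins, so I expect the flasks to end below these marks.

The forecast names winter, with 54.5% (52% to 57%) for noon, 54.4% (52% to 57%) for summer and 65.8% (63% to 69%) for winter, where it stands below my mark; of summer it says “its cooling comes too late to matter”.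

The flasks give 54.6% in noon, 54.6% in summer and 66.1% in winter, so winter leads and the forecast holds.

Winter's ρ of 3.98 stands above noon's 0.929, as the yields do. Part of winter's distance below my mark lies in the back reaction of catalyst intermediate A to partner and free catalyst, acting together with the length of the run: winter gives 74.3% without that back reaction, and 73.8% in a run ten times as long. A neighbour of summer with 0.0016 M of free catalyst has λ scaled with its charge, so ρ at 55 °C becomes 0.371 and X becomes 42.1%. That neighbour ends at 38.2%.

All constants were chosen freely; what happens was integrated by code.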